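**Plan**

1. Cuts: (i) the skipped (Z)-CH=CH of the eleven-membered ring (ring-closing metathesis of two allyl groups); (ii) the bond between tetronate C-3 and the acyl carbon (3-lithio tetronate + aldehyde, then oxidation); (iii) in ring A (the cyclohexene of the decalin), the bond from the quaternary C(CH3)(acyl) carbon to the allylic ring CH that carries the side chain; (iv) the spiro-cyclohexene (Diels–Alder).
2. Feature used for (iii): that quaternary carbon is α to a C=O and its ring neighbour is the end of a CH–CH=CH allyl unit, so the bond is an enolate/π-allyl union. Both halves are tied through CO2 as an eight-membered (Z)-allylic lactone of a malonic half-thioester fused to ring B; zerovalent palladium expels CO2 and contracts this ring to six-membered ring A.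
3. Forward: (R)-carvone → fully substituted ring B → ester with an (R)-dienol → thioester → eight-membered lactone (metathesis) → ring contraction to the trans-decalin → aldehyde. In parallel: triene + 2-acetoxyacrolein → spiro methyl tetronate. Then union, oxidation, macrocyclic Z-metathesis, deprotection.
4. Stereochemistry: ring-fusion CH from carvone; cis O/CH3/O triad from hydroxyl-directed epoxidation, a stereospecific hydride shift and an axial hydride reduction; trans ring fusion from enolate allylation; side-chain CH of ring A from (R)-epichlorohydrin by retentive (double-inversion) allylation; quaternary carbon by A(1,3) strain; spiro ring by a catalyst-controlled exo Diels–Alder reaction; (Z)-olefin by catalyst and ring strain.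

Key step: step 15

Remark: the 3-acyltetronic acid is written as the exocyclic-enol tautomer. Compounds 14–18 are epimer mixtures at the CH(CH3) or C(CH3)(COSEt) carbon (made planar in step 15) and 35 at the carbinol carbon (oxidised in step 30). In step 24 the catalyst antipode is the one that sends the diene to the Si face of C-2 of the enal.

**Route**

Step 1
Reactants: 1 (R)-epichlorohydrin
Product: 2 (R)-1-chloro-5-methylhex-4-en-2-ol
Conditions: 2-methylprop-1-enylmagnesium bromide, CuI (10 mol %), THF, −40 → −10 °C
Reagents that add atoms: 2-methylprop-1-enylmagnesium bromide CC(C)=C[Mg]Br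
Why: Copper-catalysed Grignard opening of the epoxide at its unsubstituted carbon leaves the carbinol stereocentre untouched.

Step 2
Reactants: 2 (R)-1-chloro-5-methylhex-4-en-2-ol
Product: 4 (R)-6-methylhepta-1,5-dien-3-ol, via epoxide 3 (not isolated)
Conditions: Me3S+ I− (3.5 equiv), n-BuLi (3.4 equiv), THF, −10 °C → rt
Reagents that add atoms: trimethylsulfonium iodide C[S+](C)C.[I-]
Why: The sulfonium ylide closes the chlorohydrin to the epoxide, opens it at the CH2 terminus and the β-oxido sulfonium salt eliminates dimethyl sulfide (one-carbon homologation of an epoxide to an allylic alcohol), without touching the stereocentre.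

Step 3
Reactants: 5 (R)-(−)-carvone
Product: 6 (1R,5R)-cis-carveol
Conditions: NaBH4, CeCl3·7H2O, MeOH, −20 °C
Reagents that add atoms: none
Why: Luche 1,2-reduction with axial hydride delivery gives the pseudo-equatorial alcohol cis to the isopropenyl group.

Step 4
Reactants: 6 (1R,5R)-cis-carveol
Product: 7 cis-epoxy alcohol
Conditions: VO(acac)2 (2 mol %), t-BuOOH, CH2Cl2, 0 °C → rt
Reagents that add atoms: tert-butyl hydroperoxide CC(C)(C)OO
Why: Hydroxyl-directed vanadium-catalysed epoxidation delivers oxygen to the ring alkene on the face of the OH group and leaves the isopropenyl group alone.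

Step 5
Reactants: 7 cis-epoxy alcohol
Product: 9 (2S,3S,5R)-3-(tert-butyldimethylsilyloxy)-2-methyl-5-(prop-1-en-2-yl)cyclohexan-1-one, via silyl ether 8 (not isolated)
Conditions: TBSOTf (2.2 equiv), i-Pr2NEt, 4 Å molecular sieves, CH2Cl2, −78 → −45 °C
Reagents that add atoms: tert-butyldimethylsilyl triflate CC(C)(C)[Si](C)(C)OS(=O)(=O)C(F)(F)F
Why: O-silylation then silyl-triflate-promoted non-aldol aldol (epoxy silyl ether semipinacol) rearrangement: the carbinol hydrogen, anti-periplanar to the tertiary epoxide C–O bond, shifts with inversion, so methyl and silyloxy end cis and the carbinol carbon becomes the ketone.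

Step 6
Reactants: 9 β-silyloxy ketone
Product: 10 (2S,3S,5R,6S)-3-(tert-butyldimethylsilyloxy)-2-methyl-5-(prop-1-en-2-yl)-6-(prop-2-en-1-yl)cyclohexan-1-one
Conditions: LDA, THF, −78 °C; allyl bromide, DMPU, −78 → −20 °C
Reagents that add atoms: allyl bromide C=CCBr
Why: Kinetic deprotonation on the CH2 side and alkylation of the enolate anti to the neighbouring isopropenyl-bearing carbon (and to the axial α′-methyl group) should give the trans allyl ketone.

Step 7
Reactants: 10 trans-allyl ketone
Product: 11 ring-B alcohol
Conditions: NaBH4, MeOH, −20 °C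
Reagents that add atoms: none
Why: Axial attack of the small hydride, on the face opposite the axial α-methyl group, should give the equatorial alcohol and complete the all-cis O/CH3/O triad.

Step 8
Reactants: 11 ring-B alcohol
Product: 12 bis-silyl ether
Conditions: TBSOTf, 2,6-lutidine, CH2Cl2, 0 °C
Reagents that add atoms: tert-butyldimethylsilyl triflate CC(C)(C)[Si](C)(C)OS(=O)(=O)C(F)(F)F
Why: Standard silylation of a hindered secondary alcohol with the silyl triflate.

Step 9
Reactants: 12 bis-silyl ether
Product: 13 (E)-propenyl bis-silyl ether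
Conditions: RuHCl(CO)(PPh3)3 (5 mol %), toluene, 80 °C
Reagents that add atoms: none
Why: Ruthenium hydride insertion/β-hydride elimination moves only the monosubstituted terminal alkene one position inward (the 1,1-disubstituted isopropenyl group does not insert), giving the alkenyl handle for ring-closing metathesis.

Step 10
Reactants: 13 (E)-propenyl bis-silyl ether
Product: 14 primary alcohol
Conditions: 9-BBN, THF, rt; then NaOH, H2O2, 0 °C
Reagents that add atoms: hydrogen peroxide OO
Why: Anti-Markovnikov hydroboration–oxidation in which 9-BBN takes the 1,1-disubstituted alkene far faster than the hindered internal propenyl group; the new CH(CH3) centre is not controlled and is erased in step 15.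

Step 11
Reactants: 14 primary alcohol
Product: 15 carboxylic acid
Conditions: TEMPO (20 mol %), PhI(OAc)2 (2.2 equiv), MeCN/H2O, rt
Reagents that add atoms: water O
Why: Oxoammonium oxidation of the primary alcohol through the aldehyde hydrate to the acid tolerates the alkene and the silyl ethers.

Step 12
Reactants: 15 carboxylic acid; 4 (R)-6-methylhepta-1,5-dien-3-ol
Product: 16 allylic ester
Conditions: EDC·HCl, DMAP, CH2Cl2, 0 °C → rt
Reagents that add atoms: none
Why: Steglich-type carbodiimide esterification acylates the allylic alcohol on oxygen, so its carbinol configuration is retained.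

Step 13
Reactants: 16 allylic ester
Product: 17 malonic half-thioester allyl ester
Conditions: LDA, THF, −78 °C; ClC(O)SEt, −78 °C
Reagents that add atoms: S-ethyl chlorothioformate CCSC(Cl)=O
Why: Claisen-type C-acylation of the lithium ester enolate (kept at −78 °C so the allyl ester enolate cannot rearrange) installs the thioester that later stabilises the enolate and is the aldehyde precursor.

Step 14
Reactants: 17 malonic half-thioester allyl ester
Product: 18 eight-membered (Z)-lactone
Conditions: second-generation Hoveyda–Grubbs catalyst (10 mol %), toluene (1 mM), 80 °C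
Reagents that add atoms: none
Why: Ring-closing metathesis between the propenyl and vinyl groups (the trisubstituted side-chain alkene is too hindered to initiate) closes the lactone on the trans-diequatorial ring-B template, and the ring size enforces the (Z)-alkene.

Step 15
Reactants: 18 eight-membered (Z)-lactone
Product: 19 decalin thioester with 3-methylbut-2-enyl side chain
Conditions: Pd(PPh3)4 (10 mol %), THF, 25 → 50 °C
Reagents that add atoms: none
Why: Proposed new method: Zerovalent palladium ionises the allylic C–O bond of the lactone with inversion to give an anti-configured η3-allyl complex and a malonic half-thioester carboxylate, which loses CO2 to a thioester enolate held next to the allyl cation; C–C bond formation at the distal allyl terminus, anti to palladium, then contracts the eight-membered lactone to the cyclohexene of the trans-decalin. The closest known reaction types are the palladium-catalysed decarboxylative allylation of allyl β-oxo esters and the decarboxylative ring contraction of vinyl lactones to vinylcyclopropanes; here the allyl unit lies inside a medium ring and a thioester is the stabilising group. Ring A closes in the 6-(enolexo)-endo mode on the allyl unit, the only alternative (attack at the proximal terminus) being a cyclobutane. The ring CH that carries the side chain is set by double inversion, so carbon replaces oxygen with retention of the carbinol configuration brought in with alcohol 4. The quaternary centre is set by A(1,3) strain: in the tetrasubstituted enolate the ring-fusion C–H eclipses the enolate C=C, so the allyl terminus tethered on the neighbouring ring carbon reaches only the face that leaves methyl axial and the thioester equatorial, cis to the side chain. The step needs C- over O-allylation, closure faster than syn/anti isomerisation or β-hydride elimination of the allyl complex, and survival of the thioester, all favoured by the intramolecular ion pair, the cis geometry inherited from the lactone and the mild temperature.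

Step 16
Reactants: 19 decalin thioester with 3-methylbut-2-enyl side chain
Product: 20 decalin thioester with allyl side chain
Conditions: second-generation Grubbs catalyst (5 mol %), ethylene (1 atm), CH2Cl2, 40 °C
Reagents that add atoms: ethene C=C
Why: Cross-metathesis with ethylene (ethenolysis) trims the trisubstituted side-chain alkene to the terminal allyl group needed in step 31, while the unstrained cyclohexene does not ring-open.

Step 17
Reactants: 20 decalin thioester with allyl side chain
Product: 21 decalin aldehyde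
Conditions: DIBAL-H (1.2 equiv), CH2Cl2, −78 °C; Rochelle salt
Reagents that add atoms: none
Why: Thioesters are reduced by DIBAL-H at −78 °C only as far as the aldehyde, through a stable aluminium hemithioacetal.

Step 18
Reactants: 22 (E)-2-methylpent-2-enal
Product: 23 ethyl (2E,4E)-2,4-dimethylhepta-2,4-dienoate
Conditions: Ph3P=C(CH3)CO2Et, toluene, 90 °C
Reagents that add atoms: ethyl 2-(triphenylphosphoranylidene)propanoate CCOC(=O)C(C)=P(c1ccccc1)(c1ccccc1)c1ccccc1
Why: Wittig olefination with the stabilised α-methyl ylide gives the (E)-trisubstituted enoate.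

Step 19
Reactants: 23 ethyl (2E,4E)-2,4-dimethylhepta-2,4-dienoate
Product: 24 (2E,4E)-2,4-dimethylhepta-2,4-dien-1-ol
Conditions: DIBAL-H (2.2 equiv), CH2Cl2, −78 °C
Reagents that add atoms: none
Why: 1,2-Reduction of the conjugated ester to the allylic alcohol leaves the diene geometry intact.

Step 20
Reactants: 24 (2E,4E)-2,4-dimethylhepta-2,4-dien-1-ol
Product: 25 (2E,4E)-1-bromo-2,4-dimethylhepta-2,4-diene
Conditions: CBr4, PPh3, CH2Cl2, 0 °C
Reagents that add atoms: carbon tetrabromide BrC(Br)(Br)Br
Why: Appel bromination of the primary allylic alcohol at low temperature proceeds without allylic transposition.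

Step 21
Reactants: 25 (2E,4E)-1-bromo-2,4-dimethylhepta-2,4-diene
Product: 26 (4E,6E)-4,6-dimethylnona-1,4,6-triene
Conditions: tributyl(vinyl)stannane, Pd2(dba)3 (2.5 mol %), tri(2-furyl)phosphine, THF, 50 °C
Reagents that add atoms: tributyl(vinyl)stannane C=C[Sn](CCCC)(CCCC)CCCC
Why: Stille coupling of the allylic bromide joins the vinyl group at the primary allyl terminus and keeps the conjugated (E,E)-diene.

Step 22
Reactants: 27 2,2-dimethyl-1,3-dioxan-5-one
Product: 28 2,2-dimethyl-4H-1,3-dioxin-5-yl acetate
Conditions: KHMDS, THF, −78 °C; then Ac2O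
Reagents that add atoms: acetic anhydride CC(=O)OC(C)=O
Why: O-acetylation of the potassium enolate gives the enol acetate.

Step 23
Reactants: 28 2,2-dimethyl-4H-1,3-dioxin-5-yl acetate
Product: 29 2-acetoxyacrolein
Conditions: toluene, 120 °C, then distillation
Reagents that add atoms: none
Why: Thermal retro-hetero-Diels–Alder loss of acetone unmasks the 2-acyloxy enal.

Step 24
Reactants: 26 (4E,6E)-4,6-dimethylnona-1,4,6-triene; 29 2-acetoxyacrolein
Product: 30 (1S,2R,5R)-5-ethyl-1-formyl-2,4-dimethyl-2-(prop-2-enyl)cyclohex-3-en-1-yl acetate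
Conditions: chiral primary ammonium salt catalyst [triamine H2N–CH(CH2Ph)–CH2–NH–CH(i-Bu)–CH2–N(CH2)4, 2.75 C6F5SO3H] (10 mol %), EtNO2, 0 °C → rt
Reagents that add atoms: none
Why: Iminium-activated Diels–Alder reaction in which the more nucleophilic CH(Et) diene terminus bonds to the enal CH2 (ortho/para rule), the formyl group takes the exo position away from the outside ethyl and allyl groups (exo preference of α-substituted acroleins, reinforced by the inside methyl group), and the chiral ammonium catalyst shields one enal face, fixing all three stereocentres.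

Step 25
Reactants: 30 cycloadduct aldehyde
Product: 31 (1S,2R,5R)-1-acetoxy-5-ethyl-2,4-dimethyl-2-(prop-2-enyl)cyclohex-3-ene-1-carboxylic acid
Conditions: NaClO2, NaH2PO4, 2-methylbut-2-ene, t-BuOH/H2O, 0 °C → rt
Reagents that add atoms: sodium chlorite [Na+].[O-]Cl=O
Why: Pinnick oxidation of the non-enolisable aldehyde, with the scavenger protecting both olefins from hypochlorite.

Step 26
Reactants: 31 acetoxy acid
Product: 32 methyl (1S,2R,5R)-1-acetoxy-5-ethyl-2,4-dimethyl-2-(prop-2-enyl)cyclohex-3-ene-1-carboxylate
Conditions: MeI, K2CO3, DMF, rt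
Reagents that add atoms: iodomethane CI
Why: SN2 methylation of the carboxylate gives the ester needed as the Dieckmann acceptor.

Step 27
Reactants: 32 acetoxy methyl ester
Product: 33 (5S,6R,9R)-9-ethyl-4-hydroxy-6,8-dimethyl-6-(prop-2-enyl)-1-oxaspiro[4.5]deca-3,7-dien-2-one
Conditions: LiHMDS (2.5 equiv), THF, −78 → 0 °C; aqueous HCl
Reagents that add atoms: none
Why: Dieckmann condensation of the acetate enolate onto the neighbouring ester closes the tetronic acid without touching the spiro stereocentre.

Step 28
Reactants: 33 spiro tetronic acid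
Product: 34 (5S,6R,9R)-9-ethyl-4-methoxy-6,8-dimethyl-6-(prop-2-enyl)-1-oxaspiro[4.5]deca-3,7-dien-2-one
Conditions: Me2SO4, K2CO3, acetone, rt
Reagents that add atoms: dimethyl sulfate COS(=O)(=O)OC
Why: O-methylation of the vinylogous acid gives the 4-methoxy tetronate, whose C-3 hydrogen can then be removed by base.

Step 29
Reactants: 34 spiro methyl tetronate; 21 decalin aldehyde
Product: 35 coupled carbinol
Conditions: LDA, THF, −78 °C (34 first); then 21, −78 °C
Reagents that add atoms: none
Why: C-3 lithiation of the 4-methoxy tetronate (its only acidic C–H) and 1,2-addition to the non-enolisable neopentyl aldehyde; the new carbinol centre is removed in the next step.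

Step 30
Reactants: 35 coupled carbinol
Product: 36 3-acyl-4-methoxy tetronate diene
Conditions: Dess–Martin periodinane, NaHCO3, CH2Cl2, rt
Reagents that add atoms: none
Why: Buffered Dess–Martin oxidation converts the secondary alcohol to the ketone under neutral conditions.

Step 31
Reactants: 36 3-acyl-4-methoxy tetronate diene
Product: 37 macrocyclic (Z)-olefin
Conditions: Z-selective cyclometalated ruthenium nitrato Grubbs catalyst (N-adamantyl/N-2,6-diisopropylphenyl imidazolinylidene, 2-isopropoxybenzylidene; 7.5 mol %), 1,2-dichloroethane (2 mM), 60 °C, static vacuum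
Reagents that add atoms: none
Why: Ring-closing metathesis of the two terminal allyl groups with a catalyst whose cyclometalated geometry delivers the (Z)-olefin, expected also to be the less strained isomer in the bridged eleven-membered ring.

Step 32
Reactants: 37 macrocyclic (Z)-olefin
Product: 38 bis-silyl ether of the target
Conditions: LiCl, DMSO, 60 °C; aqueous HCl
Reagents that add atoms: none
Why: Chloride SN2 demethylation of the vinylogous methyl ester, activated by the 3-acyl group, frees the tetronic acid.

Step 33
Reactants: 38 bis-silyl ether of the target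
Product: 39 CNP0259772.1
Conditions: HF·pyridine, THF/pyridine, 0 °C → rt
Reagents that add atoms: none
Why: Fluoride cleaves both secondary silyl ethers; the acyl tetronic acid and the olefins are stable to these conditions.

**Compound list**

1 | (R)-epichlorohydrin | ClC[C@H]1CO1 | starting material
2 | (R)-1-chloro-5-methylhex-4-en-2-ol | ClC[C@H](O)CC=C(C)C | intermediate
3 | (R)-2-(3-methylbut-2-en-1-yl)oxirane | CC(C)=CC[C@@H]1CO1 | intermediate (not isolated)
4 | (R)-6-methylhepta-1,5-dien-3-ol | C=C[C@H](O)CC=C(C)C | intermediate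
5 | (R)-(−)-carvone | C=C(C)[C@@H]1CC=C(C)C(=O)C1 | starting material
6 | (1R,5R)-cis-carveol | C=C(C)[C@@H]1CC=C(C)[C@H](O)C1 | intermediate
7 | cis-1,2-epoxycarveol (epoxide O, OH and isopropenyl on one face) | C=C(C)[C@@H]1C[C@@H]2O[C@]2(C)[C@H](O)C1 | intermediate
8 | TBS ether of 7 | C=C(C)[C@@H]1C[C@@H]2O[C@]2(C)[C@H](O[Si](C)(C)C(C)(C)C)C1 | intermediate (not isolated)
9 | (2S,3S,5R)-3-(tert-butyldimethylsilyloxy)-2-methyl-5-(prop-1-en-2-yl)cyclohexan-1-one | C=C(C)[C@@H]1C[C@H](O[Si](C)(C)C(C)(C)C)[C@H](C)C(=O)C1 | intermediate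
10 | (2S,3S,5R,6S)-6-allyl derivative of 9 | C=C(C)[C@@H]1C[C@H](O[Si](C)(C)C(C)(C)C)[C@H](C)C(=O)[C@H]1CC=C | intermediate
11 | ring-B alcohol (OH cis to CH3, OTBS and isopropenyl; trans to allyl) | C=C(C)[C@@H]1C[C@H](O[Si](C)(C)C(C)(C)C)[C@H](C)[C@H](O)[C@H]1CC=C | intermediate
12 | bis-TBS ether of 11 | C=C(C)[C@@H]1C[C@H](O[Si](C)(C)C(C)(C)C)[C@H](C)[C@H](O[Si](C)(C)C(C)(C)C)[C@H]1CC=C | intermediate
13 | (E)-prop-1-enyl isomer of 12 | C=C(C)[C@@H]1C[C@H](O[Si](C)(C)C(C)(C)C)[C@H](C)[C@H](O[Si](C)(C)C(C)(C)C)[C@H]1/C=C/C | intermediate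
14 | primary alcohol, 2-(ring-B)propan-1-ol (epimers at CH(CH3)) | OCC(C)[C@@H]1C[C@H](O[Si](C)(C)C(C)(C)C)[C@H](C)[C@H](O[Si](C)(C)C(C)(C)C)[C@H]1/C=C/C | intermediate
15 | 2-(ring-B)propanoic acid (epimers) | OC(=O)C(C)[C@@H]1C[C@H](O[Si](C)(C)C(C)(C)C)[C@H](C)[C@H](O[Si](C)(C)C(C)(C)C)[C@H]1/C=C/C | intermediate
16 | (R)-6-methylhepta-1,5-dien-3-yl ester of 15 | C=C[C@@H](CC=C(C)C)OC(=O)C(C)[C@@H]1C[C@H](O[Si](C)(C)C(C)(C)C)[C@H](C)[C@H](O[Si](C)(C)C(C)(C)C)[C@H]1/C=C/C | intermediate
17 | α-(ethylthiocarbonyl) derivative of 16, C(CH3)(COSEt)(CO2R) (epimers) | C=C[C@@H](CC=C(C)C)OC(=O)C(C)(C(=O)SCC)[C@@H]1C[C@H](O[Si](C)(C)C(C)(C)C)[C@H](C)[C@H](O[Si](C)(C)C(C)(C)C)[C@H]1/C=C/C | intermediate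
18 | eight-membered (Z)-allylic lactone trans-fused to ring B; α-carbon bears CH3 and COSEt, carbinol carbon (R) bears the 3-methylbut-2-enyl group | CCSC(=O)C1(C)[C@@H]2C[C@H](O[Si](C)(C)C(C)(C)C)[C@H](C)[C@H](O[Si](C)(C)C(C)(C)C)[C@H]2/C=C\[C@@H](CC=C(C)C)OC1=O | intermediate
19 | S-ethyl (1R,2R,4aS,5R,6S,7S,8aR)-5,7-bis(tert-butyldimethylsilyloxy)-1,6-dimethyl-2-(3-methylbut-2-enyl)-1,2,4a,5,6,7,8,8a-octahydronaphthalene-1-carbothioate | CCSC(=O)[C@@]1(C)[C@@H]2C[C@H](O[Si](C)(C)C(C)(C)C)[C@H](C)[C@H](O[Si](C)(C)C(C)(C)C)[C@H]2C=C[C@H]1CC=C(C)C | intermediate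
20 | 2-(prop-2-enyl) analogue of 19 | CCSC(=O)[C@@]1(C)[C@@H]2C[C@H](O[Si](C)(C)C(C)(C)C)[C@H](C)[C@H](O[Si](C)(C)C(C)(C)C)[C@H]2C=C[C@H]1CC=C | intermediate
21 | (1R,2R,4aS,5R,6S,7S,8aR)-5,7-bis(tert-butyldimethylsilyloxy)-1,6-dimethyl-2-(prop-2-enyl)-1,2,4a,5,6,7,8,8a-octahydronaphthalene-1-carbaldehyde | O=C[C@@]1(C)[C@@H]2C[C@H](O[Si](C)(C)C(C)(C)C)[C@H](C)[C@H](O[Si](C)(C)C(C)(C)C)[C@H]2C=C[C@H]1CC=C | intermediate
22 | (E)-2-methylpent-2-enal | CC/C=C(\C)C=O | starting material
23 | ethyl (2E,4E)-2,4-dimethylhepta-2,4-dienoate | CC/C=C(C)/C=C(C)/C(=O)OCC | intermediate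
24 | (2E,4E)-2,4-dimethylhepta-2,4-dien-1-ol | CC/C=C(C)/C=C(C)/CO | intermediate
25 | (2E,4E)-1-bromo-2,4-dimethylhepta-2,4-diene | CC/C=C(C)/C=C(C)/CBr | intermediate
26 | (4E,6E)-4,6-dimethylnona-1,4,6-triene | CC/C=C(C)/C=C(C)/CC=C | intermediate
27 | 2,2-dimethyl-1,3-dioxan-5-one | CC1(C)OCC(=O)CO1 | starting material
28 | 2,2-dimethyl-4H-1,3-dioxin-5-yl acetate | CC(=O)OC1=COC(C)(C)OC1 | intermediate
29 | 2-acetoxyacrolein | CC(=O)OC(=C)C=O | intermediate
30 | (1S,2R,5R)-5-ethyl-1-formyl-2,4-dimethyl-2-(prop-2-enyl)cyclohex-3-en-1-yl acetate | CC[C@@H]1C[C@@](OC(C)=O)(C=O)[C@](C)(CC=C)C=C1C | intermediate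
31 | (1S,2R,5R)-1-acetoxy-5-ethyl-2,4-dimethyl-2-(prop-2-enyl)cyclohex-3-ene-1-carboxylic acid | CC[C@@H]1C[C@@](OC(C)=O)(C(=O)O)[C@](C)(CC=C)C=C1C | intermediate
32 | methyl ester of 31 | CC[C@@H]1C[C@@](OC(C)=O)(C(=O)OC)[C@](C)(CC=C)C=C1C | intermediate
33 | (5S,6R,9R)-9-ethyl-4-hydroxy-6,8-dimethyl-6-(prop-2-enyl)-1-oxaspiro[4.5]deca-3,7-dien-2-one | CC[C@@H]1C[C@]2(OC(=O)C=C2O)[C@](C)(CC=C)C=C1C | intermediate
34 | (5S,6R,9R)-9-ethyl-4-methoxy-6,8-dimethyl-6-(prop-2-enyl)-1-oxaspiro[4.5]deca-3,7-dien-2-one | CC[C@@H]1C[C@]2(OC(=O)C=C2OC)[C@](C)(CC=C)C=C1C | intermediate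
35 | 3-[hydroxy(decalinyl)methyl] derivative of 34 (decalinyl = C-1 of 21; carbinol epimers) | CC[C@@H]1C[C@]2(OC(=O)C(C(O)[C@@]3(C)[C@@H]4C[C@H](O[Si](C)(C)C(C)(C)C)[C@H](C)[C@H](O[Si](C)(C)C(C)(C)C)[C@H]4C=C[C@H]3CC=C)=C2OC)[C@](C)(CC=C)C=C1C | intermediate
36 | 3-(decalinylcarbonyl)-4-methoxy spirotetronate with two allyl groups | CC[C@@H]1C[C@]2(OC(=O)C(C(=O)[C@@]3(C)[C@@H]4C[C@H](O[Si](C)(C)C(C)(C)C)[C@H](C)[C@H](O[Si](C)(C)C(C)(C)C)[C@H]4C=C[C@H]3CC=C)=C2OC)[C@](C)(CC=C)C=C1C | intermediate
37 | macrocyclic (Z)-olefin: 4-O-methyl bis-TBS ether of the target | CC[C@@H]1C[C@]23OC(=O)C(C(=O)[C@@]4(C)[C@@H]5C[C@H](O[Si](C)(C)C(C)(C)C)[C@H](C)[C@H](O[Si](C)(C)C(C)(C)C)[C@H]5C=C[C@H]4C/C=C\C[C@]2(C)C=C1C)=C3OC | intermediate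
38 | bis-TBS ether of the target | CC[C@@H]1C[C@]23OC(=O)/C(=C(\O)[C@@]4(C)[C@@H]5C[C@H](O[Si](C)(C)C(C)(C)C)[C@H](C)[C@H](O[Si](C)(C)C(C)(C)C)[C@H]5C=C[C@H]4C/C=C\C[C@]2(C)C=C1C)C3=O | intermediate
39 | CNP0259772.1 | CC[C@@H]1C[C@]23OC(=O)/C(=C(\O)[C@@]4(C)[C@@H]5C[C@H](O)[C@H](C)[C@H](O)[C@H]5C=C[C@H]4C/C=C\C[C@]2(C)C=C1C)C3=O | target

**Count and risks**

Total step count: 33. Longest linear sequence: 20 steps (steps 3–17 and 29–33, from carvone 5).

Steps most likely to fail:

1. Step 15 (proposed new method). Decarboxylation may be slower than syn/anti isomerisation or β-hydride elimination of the allyl complex, the carboxylate may simply re-close to lactone isomers, or facial control at the enolate may be poor. Fallback with known chemistry, setting out from 17: iridium-catalysed decarboxylative allylic alkylation ([Ir(cod)Cl]2, chiral phosphoramidite ligand, THF, 50 °C) forms the C–C bond at the substituted allyl terminus and gives the branched diene thioester F1. Ring-closing metathesis between its vinyl and propenyl groups (second-generation Grubbs catalyst, CH2Cl2, 40 °C) then closes ring A directly and returns to the route at 19. This detour gives up the ring contraction, puts both new stereocentres under catalyst control, and also bypasses lactone 18.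

2. Step 31. Strain in the bridged eleven-membered ring may stall ring closure, or allow oligomerisation and loss of Z-selectivity. Fallback, setting out from 20 and 34: Z-selective cross-metathesis of the two allyl groups (same ruthenium catalyst, excess 34) gives the (Z)-linked thioester F2. LDA (2.2 equiv, THF, −78 → 0 °C) then lithiates the tetronate at C-3, and the anion acylates intramolecularly with the non-enolisable thioester, closing the macrocycle at the ketone. The fallback returns at 37 and leaves out steps 17, 29 and 30.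

3. Step 24. The diene terminus with an inside methyl group may be too unreactive under iminium catalysis, or enantiofacial and exo control may be insufficient. Fallback, setting out from 26: thermal exo-selective Diels–Alder reaction (toluene, 120 °C, BHT) with the known chiral dienophile (R)-2-tert-butyl-5-methylene-1,3-dioxolan-4-one F3, to which the diene adds anti to the tert-butyl group, gives spiro-dioxolanone F4. Methanolysis (NaOMe, MeOH) gives hydroxy ester F5, and acetylation (Ac2O, DMAP, Et3N) returns to the route at 32.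

**Further compounds**

F1 | step 15 | branched allylation product, S-ethyl 2-methyl-2-(ring-B)-3-vinyl-6-methylhept-5-enethioate | CCSC(=O)[C@](C)([C@@H](C=C)CC=C(C)C)[C@@H]1C[C@H](O[Si](C)(C)C(C)(C)C)[C@H](C)[C@H](O[Si](C)(C)C(C)(C)C)[C@H]1/C=C/C
F2 | step 31 | (Z)-cross-metathesis product of 20 and 34 | CCSC(=O)[C@@]1(C)[C@@H]2C[C@H](O[Si](C)(C)C(C)(C)C)[C@H](C)[C@H](O[Si](C)(C)C(C)(C)C)[C@H]2C=C[C@H]1C/C=C\C[C@]3(C)C=C(C)[C@H](CC)C[C@]34OC(=O)C=C4OC
F3 | step 24 | (R)-2-tert-butyl-5-methylene-1,3-dioxolan-4-one | C=C1O[C@@H](C(C)(C)C)OC1=O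
F4 | step 24 | spiro-dioxolanone cycloadduct | CC[C@@H]1C[C@]2(O[C@@H](C(C)(C)C)OC2=O)[C@](C)(CC=C)C=C1C
F5 | step 24 | methyl (1S,2R,5R)-5-ethyl-1-hydroxy-2,4-dimethyl-2-(prop-2-enyl)cyclohex-3-ene-1-carboxylate | CC[C@@H]1C[C@@](O)(C(=O)OC)[C@](C)(CC=C)C=C1C
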